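## The problem

The target is an achiral diaryl ether: a 6-hydroxy-3-pentylisocoumarin (ring A is the benzo ring, ring B the pyranone) whose C8 oxygen carries ring C, a fully substituted olivetolic acid unit (C1' CO2H, C2' pentyl, C3' the ether oxygen, C4' OH, C5' H, C6' OH). There is no stereocentre, so every selectivity question is one of position. The hard bond is the diaryl ether: its oxygen lies between a pentyl chain and an oxygen substituent on ring C and peri to the lactone carbonyl on ring A, so an aryl C–O coupling would have to join two doubly ortho-substituted partners. Ring C hides a symmetry, because the carboxyl group and the ether oxygen occupy the two equivalent positions of olivetol that flank the pentyl chain. Three features set the order of events: the 2,4-dihydroxy-6-alkylbenzoic acid loses CO2 under heat or strong acid, the enol lactone opens with hydroxide or alkoxide and its C3=C4 bond can be hydrogenated, and the electron-rich rings compete in every electrophilic step. The feature that opens the route is the 1,3,5-pattern of ring A, with oxygen at C6 and C8 and the carbon substituent at C4a all meta to one another: this is what a cyclobutenone and an ynol ether give in a vinylketene benzannulation, with the ynol ether oxygen ending as the oxygen at C8. Ring A can therefore be grown on the oxygen of a finished ring C, and what remains is to bring C1 to C8a and close ring B.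

## Retrosynthesis

**31 from 30.** The three phenolic O–H bonds are traced back to benzyl ethers in acid 30. One protecting group for all three hydroxyls means a single neutral hydrogenolysis at room temperature as the last step, which suits the decarboxylation-prone acid. Methyl ethers would need a boron halide at the end, and silyl ethers next to a free phenol would migrate earlier in the route. The forward step must spare the C3=C4 bond.

**30 from 29.** The lactone bond C1–O2 is cut and the ring C acid is masked as a tert-butyl ester, giving the open keto diester 29. One acid treatment should both lactonise and remove the tert-butyl group, so no base ever meets the enol lactone. A methyl or benzyl ester on ring C would not survive the organolithium steps that precede, and a late saponification would open ring B.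

**29 from 25 and 27.** The C4–C3 bond is cut: the ring A methyl group of toluate 25 becomes C4, and Weinreb amide 27 (from hexanoyl chloride 26) supplies C3 with the pentyl chain. This uses the methyl group that the benzannulation leaves at C4a. An alkyne coupling and cycloisomerisation would need a halide at C4a as well as the carboxyl at C8a, that is two ring A functionalisations instead of one.

**25 from 23, 22 and 21.** The C8a–C1 bond is cut to aryl bromide 23 (bromine–lithium exchange, chloroformate), and the bromide goes back through bromophenol 22 to phenol 21. C8a is para to the free hydroxyl of 21, so the hydroxyl is used as the director before it is benzylated. This is the least secure regiochemical step of the plan. For it to work at all, ring C must not compete, which fixes how ring C is built (see below).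

**21 from 13 and 16.** The key cut removes three bonds of ring A at once (C6–C7, C8–C8a, C5–C6) and gives 3-methylcyclobut-2-en-1-one 16 and aryl ethynyl ether 13. It replaces the hindered aryl C–O coupling by formation of a ring on the oxygen atom. The precursors are a four-carbon ketone and an ether of the complete ring C.

**13 from 11, 8 and 9.** The O–C(sp) bond is cut to phenol 8 and trichloroethylene 9. The phenoxide adds to dichloroacetylene 10 formed in the flask, giving dichlorovinyl ether 11, and n-BuLi converts this to 13. The oxygen of the future diaryl ether is thus alkynylated, not arylated, and steric hindrance at the phenol matters little for so small an electrophile.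

**8 from 5, 3, 2 and 1.** Both substituents next to the pentyl chain are traced to bromine atoms in the symmetric dibromide 3, made from olivetol 1 through dibenzyl ether 2. The first bromine–lithium exchange gives ester 5, the second gives the phenol. Against a late carboxylation of the free resorcinol ring, this fixes the carboxyl position by symmetry and avoids a choice between C1' and C5' in the presence of the ring A phenol. Against a formylation and oxidative route to the ring C phenol, it leaves ring C with an electron-withdrawing ester and only one free position (C5', between two benzyloxy groups) when ring A is brominated.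

**16 from 14.** The methyl group is cut from the cyclobutenone: MeLi adds to 3-ethoxycyclobut-2-en-1-one 14 and acid transposes the carbonyl group.

## Roads not taken

**Alternative 1:** Ring C would be made last, on the finished isocoumarin. The cut goes through C1'–C2' and C5'–C6'. Hydroxyisocoumarin A1 would be converted to the α-aryloxy enone A2. Dibenzyl malonate A3 would add to A2 in a Michael reaction, and a Claisen closure of the methyl ketone onto a malonate ester would give cyclohexane-1,3-dione A4, to be dehydrogenated to the resorcylate.
- Merits: carboxyl, pentyl and both hydroxyls of ring C arrive in one step with no positional question, and ring A comes from an orsellinate, so no electrophilic substitution on ring A has to be steered. In both respects this road is better than the chosen plan, which spends four steps on the ring C pattern and relies on a para-bromination.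
- Weak points: the hydroxyl of A1 is hydrogen-bonded to the lactone carbonyl and hindered, so making A2 is difficult. A2 is a β-alkyl enone with an oxygen donor on the α-carbon and a poor Michael acceptor. The alkoxide base would meet the enol lactone. The aromatisation of A4 needs an oxidant or halogen in the presence of the electron-rich C4 and ring A.
- Comparison: the chosen plan sets against this a key step that is electronically matched and neutral, and a ring B that is only closed after all strongly basic steps.

**Alternative 2:** Ring C would again be made last, by a Diels–Alder benzannulation. The cut goes through C2'–C3' and C1'–C6': the aryloxy bis(silyloxy)diene A5 and benzyl oct-2-ynoate A6 would combine, and loss of methanol would give resorcylate A7.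
- Merits: A7 is one hydrogenolysis from the target, the regiochemistry of such dienes with ynoates is dependable, and no carboxylation or ring A substitution is needed. In step count after the key step this road is clearly shorter than the chosen plan.
- Weak points: A5 has to come from A1 by O-alkylation with a 4-haloacetoacetate (the same poor nucleophile as above), its reacting terminus carries the bulky aryloxy group, and a β-alkyl ynoate is a sluggish dienophile. The heat then needed favours silyl migration and decomposition of the diene.
- Comparison: the chosen plan pairs an electron-rich alkyne with a strongly electrophilic ketene and puts the steric load on an sp carbon. It pays for this with a longer sequence after the key step.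

**Alternative 3:** Ring B would be made in one step from a preformed diaryl ether. The cut removes C4a–C4, C8a–C1 and C1–O2: aryl iodide A8 and 2-pentyloxirane A9 would be joined under carbonylative Catellani conditions to dihydroisocoumarin A10.
- Merits: C1 enters at the carbon that bore iodine and C4 at its free ortho neighbour, so the positional question that the chosen plan answers with a para-bromination does not arise.
- Weak points: A8 is itself the doubly hindered diaryl ether and needs the aryl C–O coupling that the benzannulation avoids. Epoxide Catellani reactions tend to end by C–O bond formation to a dihydrobenzofuran, which the carbonylative ending would have to outrun. A10 is at the wrong oxidation level, with a C3 stereocentre that must be destroyed by a dehydrogenation next to benzyl ethers. Its methyl ether needs a boron halide, and ring C still lacks its carboxyl group.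
- Comparison: the chosen plan is less certain at C8a but needs no oxidation-level correction and no hindered ether coupling.

Key step: step 8

Remark: 3-ethoxycyclobut-2-en-1-one (14) is treated as a purchasable reagent. Positions are numbered C1–C8a on the isocoumarin and C1'–C6' on ring C, with C1' bearing the carboxyl group.

## Route

**Step 1**
Reactants: 1 olivetol (5-pentylbenzene-1,3-diol)
Product: 2 1,3-bis(benzyloxy)-5-pentylbenzene
Conditions: BnBr (2.3 equiv), K2CO3, DMF, 60 °C
Reagents that add atoms: benzyl bromide, BrCc1ccccc1
Why: Williamson etherification of both phenols; benzyl ethers tolerate the organolithium steps and all leave together in the last step.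

**Step 2**
Reactants: 2 1,3-bis(benzyloxy)-5-pentylbenzene
Product: 3 1,5-bis(benzyloxy)-2,4-dibromo-3-pentylbenzene
Conditions: NBS (2.1 equiv), MeCN, 0 °C to rt, dark
Reagents that add atoms: N-bromosuccinimide, O=C1CCC(=O)N1Br
Why: Electrophilic aromatic bromination; each bromine enters para to one benzyloxy group and ortho to the other, at the two equivalent positions flanking the pentyl chain, as is usual for 5-alkylresorcinol diethers, and the position between the two ethers stays free.

**Step 3**
Reactants: 3 1,5-bis(benzyloxy)-2,4-dibromo-3-pentylbenzene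
Product: 5 tert-butyl 4,6-bis(benzyloxy)-3-bromo-2-pentylbenzoate, via aryllithium 4 (not isolated)
Conditions: n-BuLi (1.0 equiv), THF, −78 °C; then Boc2O, −78 to 0 °C
Reagents that add atoms: di-tert-butyl dicarbonate, CC(C)(C)OC(=O)OC(=O)OC(C)(C)C
Why: Bromine–lithium exchange of one of two equivalent bromides (a second exchange on the same ring is disfavoured), then acylation of the aryllithium by Boc2O; the tert-butyl ester, shielded by both ortho substituents, is the organolithium-stable form of the ring C carboxyl group.

**Step 4**
Reactants: 5 tert-butyl 4,6-bis(benzyloxy)-3-bromo-2-pentylbenzoate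
Product: 8 tert-butyl 4,6-bis(benzyloxy)-3-hydroxy-2-pentylbenzoate, via ester aryllithium 6 (not isolated), via arylboronate 7 (not isolated)
Conditions: n-BuLi (1.05 equiv), THF, −78 °C; B(OMe)3; then H2O2, aq NaOH, 0 °C
Reagents that add atoms: hydrogen peroxide, OO
Why: Bromine–lithium exchange is far faster at −78 °C than addition to the doubly ortho-shielded tert-butyl ester; borylation and oxidative aryl migration from boron to oxygen turn the C–Br bond into the phenol.

**Step 5**
Reactants: 8 tert-butyl 4,6-bis(benzyloxy)-3-hydroxy-2-pentylbenzoate; 9 trichloroethylene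
Product: 11 tert-butyl 4,6-bis(benzyloxy)-3-{[(E)-1,2-dichloroethenyl]oxy}-2-pentylbenzoate, via dichloroacetylene 10 (not isolated)
Conditions: Cl2C=CHCl (2 equiv), K2CO3, DMF, 70 °C
Reagents that add atoms: none
Why: The base eliminates HCl from trichloroethylene and the phenoxide adds anti to the dichloroacetylene so formed, giving the (E)-dichlorovinyl ether; this is the established route from phenols to the precursors of aryl ynol ethers.

**Step 6**
Reactants: 11 tert-butyl 4,6-bis(benzyloxy)-3-{[(E)-1,2-dichloroethenyl]oxy}-2-pentylbenzoate
Product: 13 tert-butyl 4,6-bis(benzyloxy)-3-(ethynyloxy)-2-pentylbenzoate, via lithium acetylide 12 (not isolated)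
Conditions: n-BuLi (2.2 equiv, slow addition), THF, −78 °C; H2O (pH 7 buffer), −78 to 0 °C; used at once
Reagents that add atoms: none
Why: Deprotonation, loss of LiCl and chlorine–lithium exchange lead to acetylide 12, and protonation gives the terminal ynol ether (dichlorovinyl ether to ynol ether conversion); the vinyl C–H and the C–Cl bond consume n-BuLi much faster than the shielded ester can.

**Step 7**
Reactants: 14 3-ethoxycyclobut-2-en-1-one
Product: 16 3-methylcyclobut-2-en-1-one, via lithium alkoxide 15 (not isolated)
Conditions: MeLi, Et2O, −78 °C; then 1 M HCl, 0 °C; kept as a cold solution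
Reagents that add atoms: methyllithium, [Li]C; water, O
Why: 1,2-Addition of MeLi to the vinylogous ester, then acid hydrolysis of the enol ether with loss of water, transposes the carbonyl group (Stork–Danheiser-type alkylative transposition), the standard entry to 3-alkylcyclobutenones.

**Step 8**
Reactants: 16 3-methylcyclobut-2-en-1-one; 13 tert-butyl 4,6-bis(benzyloxy)-3-(ethynyloxy)-2-pentylbenzoate
Product: 21 tert-butyl 4,6-bis(benzyloxy)-3-(3-hydroxy-5-methylphenoxy)-2-pentylbenzoate, via vinylketene 17 (not isolated), via vinylcyclobutenone 18 (not isolated), via dienylketene 19 (not isolated), via cyclohexadienone 20 (not isolated)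
Conditions: 16 (1.5 equiv), toluene (degassed), 80 °C then 110 °C, sealed tube
Reagents that add atoms: none
Why: At 80 °C cyclobutenone 16 opens by a conrotatory 4π-electrocyclic reaction to vinylketene 17, and the ynol ether adds to it in a (2+2) cycloaddition in which the nucleophilic terminal CH of 13 bonds to the ketene carbonyl carbon (C6–C7) and the oxygen-bearing carbon to the ketene α-carbon (C8–C8a), giving vinylcyclobutenone 18. A second 4π opening of 18 gives dienylketene 19, whose thermal disrotatory 6π-electrocyclisation over six carbon atoms (bond C5–C6) closes ring A as cyclohexadienone 20; enolisation then gives phenol 21. The closest known reaction type is the Danheiser benzannulation of 3-alkylcyclobutenones with alkoxy- and silyloxyacetylenes, which gives 5-alkylresorcinol monoethers in this orientation; the aryl ether used here is a further member of the ynol ether class. No stereocentre is formed. The one selectivity needed is the orientation of the (2+2) step, and it is secured by the polarisation of the ynol ether, whose oxygen lone pair makes the CH carbon the nucleophile for the electrophilic ketene carbon, so that the aryloxy group ends meta to both the new hydroxyl and the methyl group. An aryl ynol ether has no alkyl C–H on oxygen for a retro-ene loss of ketene, and the two ortho substituents of ring C shield it against self-addition, so it should last at the temperature at which 16 opens; 16 is volatile and is therefore used in excess.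

**Step 9**
Reactants: 21 tert-butyl 4,6-bis(benzyloxy)-3-(3-hydroxy-5-methylphenoxy)-2-pentylbenzoate
Product: 22 tert-butyl 4,6-bis(benzyloxy)-3-(2-bromo-5-hydroxy-3-methylphenoxy)-2-pentylbenzoate
Conditions: NBS (1.0 equiv), DMF, −20 to 0 °C, dark
Reagents that add atoms: N-bromosuccinimide, O=C1CCC(=O)N1Br
Why: Electrophilic bromination of a phenol para to the free hydroxyl (NBS in DMF favours para attack, as with other 3,5-disubstituted phenols); ring C is deactivated by its ester and its one remaining C–H lies between two benzyloxy groups, so ring A should react alone.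

**Step 10**
Reactants: 22 tert-butyl 4,6-bis(benzyloxy)-3-(2-bromo-5-hydroxy-3-methylphenoxy)-2-pentylbenzoate
Product: 23 tert-butyl 4,6-bis(benzyloxy)-3-[5-(benzyloxy)-2-bromo-3-methylphenoxy]-2-pentylbenzoate
Conditions: BnBr, K2CO3, DMF, rt
Reagents that add atoms: benzyl bromide, BrCc1ccccc1
Why: Williamson etherification; the acidic phenol is masked before the exchange step with the same group that ring C carries.

**Step 11**
Reactants: 23 tert-butyl 4,6-bis(benzyloxy)-3-[5-(benzyloxy)-2-bromo-3-methylphenoxy]-2-pentylbenzoate
Product: 25 tert-butyl 4,6-bis(benzyloxy)-3-[5-(benzyloxy)-2-(methoxycarbonyl)-3-methylphenoxy]-2-pentylbenzoate, via ring A aryllithium 24 (not isolated)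
Conditions: n-BuLi (1.05 equiv), THF, −78 °C; then ClCO2Me, −78 to 0 °C
Reagents that add atoms: methyl chloroformate, COC(=O)Cl
Why: Bromine–lithium exchange and C-acylation by the chloroformate place C1 on C8a; the doubly ortho-substituted methyl ester formed does not take up a second aryllithium.

**Step 12**
Reactants: 26 hexanoyl chloride
Product: 27 N-methoxy-N-methylhexanamide
Conditions: MeONHMe·HCl, K2CO3, EtOAc/H2O, 0 °C to rt
Reagents that add atoms: N,O-dimethylhydroxylamine hydrochloride, CNOC.Cl
Why: Schotten–Baumann acylation to the Weinreb amide, which delivers an acyl group to a carbanion without over-addition.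

**Step 13**
Reactants: 25 tert-butyl 4,6-bis(benzyloxy)-3-[5-(benzyloxy)-2-(methoxycarbonyl)-3-methylphenoxy]-2-pentylbenzoate; 27 N-methoxy-N-methylhexanamide
Product: 29 tert-butyl 4,6-bis(benzyloxy)-3-[5-(benzyloxy)-2-(methoxycarbonyl)-3-(2-oxoheptyl)phenoxy]-2-pentylbenzoate, via benzyllithium 28 (not isolated)
Conditions: LiN(iPr)2 (1.3 equiv), THF, −78 °C; then 27, −78 to −20 °C; aq NH4Cl
Reagents that add atoms: none
Why: Lateral lithiation of the ortho-toluate (the methyl ester makes the ring A methyl group the most acidic C–H) and acylation by the Weinreb amide form C4–C3; the benzylic CH2 of the ring C pentyl chain is secondary and wedged between the tert-butyl ester and the aryloxy group, so it should not be deprotonated.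

**Step 14**
Reactants: 29 tert-butyl 4,6-bis(benzyloxy)-3-[5-(benzyloxy)-2-(methoxycarbonyl)-3-(2-oxoheptyl)phenoxy]-2-pentylbenzoate
Product: 30 4,6-bis(benzyloxy)-3-{[6-(benzyloxy)-1-oxo-3-pentyl-1H-isochromen-8-yl]oxy}-2-pentylbenzoic acid
Conditions: CF3CO2H/CH2Cl2 (1:2), rt (to 40 °C if needed)
Reagents that add atoms: none
Why: Acid-catalysed enol lactonisation (6-exo attack of the enol oxygen on the methyl ester, loss of methanol) closes ring B as the isocoumarin, and the same acid cleaves the tert-butyl ester by loss of isobutene; aryl benzyl ethers survive dilute CF3CO2H at room temperature.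

**Step 15**
Reactants: 30 4,6-bis(benzyloxy)-3-{[6-(benzyloxy)-1-oxo-3-pentyl-1H-isochromen-8-yl]oxy}-2-pentylbenzoic acid
Product: 31 4,6-dihydroxy-3-[(6-hydroxy-1-oxo-3-pentyl-1H-isochromen-8-yl)oxy]-2-pentylbenzoic acid (CNP0439913.0)
Conditions: H2 (1 atm), 10% Pd/C, EtOAc/MeOH, rt
Reagents that add atoms: none
Why: Hydrogenolysis of the three aryl benzyl ethers under neutral conditions at room temperature, which the decarboxylation-prone resorcylic acid and the enol lactone should tolerate; the reaction is stopped after uptake of three equivalents of hydrogen.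

## Compound list

1 | olivetol (5-pentylbenzene-1,3-diol) | CCCCCc1cc(O)cc(O)c1 | starting material
2 | 1,3-bis(benzyloxy)-5-pentylbenzene | CCCCCc1cc(OCc2ccccc2)cc(OCc2ccccc2)c1 | intermediate
3 | 1,5-bis(benzyloxy)-2,4-dibromo-3-pentylbenzene | CCCCCc1c(Br)c(OCc2ccccc2)cc(OCc2ccccc2)c1Br | intermediate
4 | [4,6-bis(benzyloxy)-3-bromo-2-pentylphenyl]lithium | CCCCCc1c(Br)c(OCc2ccccc2)cc(OCc2ccccc2)c1[Li] | intermediate (not isolated)
5 | tert-butyl 4,6-bis(benzyloxy)-3-bromo-2-pentylbenzoate | CCCCCc1c(Br)c(OCc2ccccc2)cc(OCc2ccccc2)c1C(=O)OC(C)(C)C | intermediate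
6 | tert-butyl 4,6-bis(benzyloxy)-3-lithio-2-pentylbenzoate | CCCCCc1c([Li])c(OCc2ccccc2)cc(OCc2ccccc2)c1C(=O)OC(C)(C)C | intermediate (not isolated)
7 | tert-butyl 4,6-bis(benzyloxy)-3-(dimethoxyboranyl)-2-pentylbenzoate | CCCCCc1c(B(OC)OC)c(OCc2ccccc2)cc(OCc2ccccc2)c1C(=O)OC(C)(C)C | intermediate (not isolated)
8 | tert-butyl 4,6-bis(benzyloxy)-3-hydroxy-2-pentylbenzoate | CCCCCc1c(O)c(OCc2ccccc2)cc(OCc2ccccc2)c1C(=O)OC(C)(C)C | intermediate
9 | trichloroethylene | ClC=C(Cl)Cl | starting material
10 | dichloroacetylene | ClC#CCl | intermediate (not isolated)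
11 | tert-butyl 4,6-bis(benzyloxy)-3-{[(E)-1,2-dichloroethenyl]oxy}-2-pentylbenzoate | CCCCCc1c(O/C(Cl)=C\Cl)c(OCc2ccccc2)cc(OCc2ccccc2)c1C(=O)OC(C)(C)C | intermediate
12 | tert-butyl 4,6-bis(benzyloxy)-3-[(lithioethynyl)oxy]-2-pentylbenzoate | CCCCCc1c(OC#C[Li])c(OCc2ccccc2)cc(OCc2ccccc2)c1C(=O)OC(C)(C)C | intermediate (not isolated)
13 | tert-butyl 4,6-bis(benzyloxy)-3-(ethynyloxy)-2-pentylbenzoate | CCCCCc1c(OC#C)c(OCc2ccccc2)cc(OCc2ccccc2)c1C(=O)OC(C)(C)C | intermediate
14 | 3-ethoxycyclobut-2-en-1-one | CCOC1=CC(=O)C1 | starting material
15 | lithium 3-ethoxy-1-methylcyclobut-2-en-1-olate (racemic) | CCOC1=CC(C)(O[Li])C1 | intermediate (not isolated)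
16 | 3-methylcyclobut-2-en-1-one | CC1=CC(=O)C1 | intermediate
17 | 3-methylbuta-1,3-dien-1-one | CC(=C)C=C=O | intermediate (not isolated)
18 | tert-butyl 4,6-bis(benzyloxy)-3-{[3-oxo-4-(prop-1-en-2-yl)cyclobut-1-en-1-yl]oxy}-2-pentylbenzoate (racemic) | CCCCCc1c(OC2=CC(=O)C2C(C)=C)c(OCc2ccccc2)cc(OCc2ccccc2)c1C(=O)OC(C)(C)C | intermediate (not isolated)
19 | tert-butyl 4,6-bis(benzyloxy)-3-{[(3E)-5-methyl-1-oxohexa-1,3,5-trien-3-yl]oxy}-2-pentylbenzoate | CCCCCc1c(O/C(C=C=O)=C/C(C)=C)c(OCc2ccccc2)cc(OCc2ccccc2)c1C(=O)OC(C)(C)C | intermediate (not isolated)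
20 | tert-butyl 4,6-bis(benzyloxy)-3-[(5-methyl-3-oxocyclohexa-1,5-dien-1-yl)oxy]-2-pentylbenzoate | CCCCCc1c(OC2=CC(=O)CC(C)=C2)c(OCc2ccccc2)cc(OCc2ccccc2)c1C(=O)OC(C)(C)C | intermediate (not isolated)
21 | tert-butyl 4,6-bis(benzyloxy)-3-(3-hydroxy-5-methylphenoxy)-2-pentylbenzoate | CCCCCc1c(Oc2cc(O)cc(C)c2)c(OCc2ccccc2)cc(OCc2ccccc2)c1C(=O)OC(C)(C)C | intermediate
22 | tert-butyl 4,6-bis(benzyloxy)-3-(2-bromo-5-hydroxy-3-methylphenoxy)-2-pentylbenzoate | CCCCCc1c(Oc2cc(O)cc(C)c2Br)c(OCc2ccccc2)cc(OCc2ccccc2)c1C(=O)OC(C)(C)C | intermediate
23 | tert-butyl 4,6-bis(benzyloxy)-3-[5-(benzyloxy)-2-bromo-3-methylphenoxy]-2-pentylbenzoate | CCCCCc1c(Oc2cc(OCc3ccccc3)cc(C)c2Br)c(OCc2ccccc2)cc(OCc2ccccc2)c1C(=O)OC(C)(C)C | intermediate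
24 | tert-butyl 4,6-bis(benzyloxy)-3-[5-(benzyloxy)-2-lithio-3-methylphenoxy]-2-pentylbenzoate | CCCCCc1c(Oc2cc(OCc3ccccc3)cc(C)c2[Li])c(OCc2ccccc2)cc(OCc2ccccc2)c1C(=O)OC(C)(C)C | intermediate (not isolated)
25 | tert-butyl 4,6-bis(benzyloxy)-3-[5-(benzyloxy)-2-(methoxycarbonyl)-3-methylphenoxy]-2-pentylbenzoate | CCCCCc1c(Oc2cc(OCc3ccccc3)cc(C)c2C(=O)OC)c(OCc2ccccc2)cc(OCc2ccccc2)c1C(=O)OC(C)(C)C | intermediate
26 | hexanoyl chloride | CCCCCC(=O)Cl | starting material
27 | N-methoxy-N-methylhexanamide | CCCCCC(=O)N(C)OC | intermediate
28 | tert-butyl 4,6-bis(benzyloxy)-3-[5-(benzyloxy)-3-(lithiomethyl)-2-(methoxycarbonyl)phenoxy]-2-pentylbenzoate | CCCCCc1c(Oc2cc(OCc3ccccc3)cc(C[Li])c2C(=O)OC)c(OCc2ccccc2)cc(OCc2ccccc2)c1C(=O)OC(C)(C)C | intermediate (not isolated)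
29 | tert-butyl 4,6-bis(benzyloxy)-3-[5-(benzyloxy)-2-(methoxycarbonyl)-3-(2-oxoheptyl)phenoxy]-2-pentylbenzoate | CCCCCc1c(Oc2cc(OCc3ccccc3)cc(CC(=O)CCCCC)c2C(=O)OC)c(OCc2ccccc2)cc(OCc2ccccc2)c1C(=O)OC(C)(C)C | intermediate
30 | 4,6-bis(benzyloxy)-3-{[6-(benzyloxy)-1-oxo-3-pentyl-1H-isochromen-8-yl]oxy}-2-pentylbenzoic acid | CCCCCc1cc2cc(OCc3ccccc3)cc(Oc3c(OCc4ccccc4)cc(OCc4ccccc4)c(C(=O)O)c3CCCCC)c2c(=O)o1 | intermediate
31 | 4,6-dihydroxy-3-[(6-hydroxy-1-oxo-3-pentyl-1H-isochromen-8-yl)oxy]-2-pentylbenzoic acid | CCCCCc1cc2cc(O)cc(Oc3c(O)cc(O)c(C(=O)O)c3CCCCC)c2c(=O)o1 | target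

## Step count and least certain steps

Total: 15 steps. Longest linear sequence: 13 steps (steps 1–6, 8–11, 13–15).

**Step 8 (key step).** The most likely failure is loss of the terminal aryl ynol ether by oligomerisation or hydration before the ketene is there to trap it, because 16 only opens near 80 °C. A lesser problem is acylation of the product phenol by excess ketene, which brief K2CO3/MeOH treatment of the crude would reverse. Fallback: the same vinylketene 17 is generated at room temperature by photochemical Wolff rearrangement. Commercial 3-methylbut-3-en-2-one is converted by deacylative diazo transfer into 1-diazo-3-methylbut-3-en-2-one F1. F1 is irradiated with 13 in CH2Cl2 and the photolysate is warmed to complete ring opening and electrocyclisation. This sets out from 13 and returns to the route at 21.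

**Step 6.** n-BuLi may attack the tert-butyl ester, or displace a benzyloxy group ortho to it, while the chlorine–lithium exchange is still under way; the ynol ether may also be hydrated on work-up. Fallback from phenol 8, without alkyllithium: Chan–Lam O-vinylation (trivinylboroxine–pyridine complex, Cu(OAc)2, pyridine) gives tert-butyl 4,6-bis(benzyloxy)-3-(ethenyloxy)-2-pentylbenzoate F2. Bromine addition at −78 °C gives tert-butyl 4,6-bis(benzyloxy)-3-(1,2-dibromoethoxy)-2-pentylbenzoate F3. Double dehydrobromination with LiN(iPr)2 (3 equiv) and protonation returns to the route at 13.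

**Step 9.** Bromination may occur ortho to the hydroxyl (at the future C5 or C7) instead of para, because the aryloxy group also directs para to itself and the wanted position is the more crowded one. Fallback from 21: the phenol is silylated (iPr3SiCl, imidazole) to tert-butyl 4,6-bis(benzyloxy)-3-{3-methyl-5-[(triisopropylsilyl)oxy]phenoxy}-2-pentylbenzoate F4, whose bulky silyl ether screens both ortho positions. NBS then gives tert-butyl 4,6-bis(benzyloxy)-3-{2-bromo-3-methyl-5-[(triisopropylsilyl)oxy]phenoxy}-2-pentylbenzoate F5, and Bu4NF removes the silyl group, returning to the route at 22.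

**Step 14.** Lactonisation of the hindered methyl ester may be slow, and during a long exposure to acid benzyl ethers may be eroded or the electron-rich ring C acid may lose CO2 once it is free. Fallback from 29: the ketone enolate (NaH, THF) closes the lactone by O-acylation to tert-butyl 4,6-bis(benzyloxy)-3-{[6-(benzyloxy)-1-oxo-3-pentyl-1H-isochromen-8-yl]oxy}-2-pentylbenzoate F6. The tert-butyl ester is then cleaved without protic acid (Me3SiOSO2CF3, 2,6-lutidine, then water), returning to the route at 30.

**Step 15.** The C3=C4 bond of the enol lactone may be reduced while the most hindered benzyl ether is still being cleaved. Fallback from 30: Lewis-acid debenzylation with BCl3 and pentamethylbenzene in CH2Cl2 at −78 °C, which touches neither the alkene nor the acid and leads directly to 31; no new compound is made.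

## Further compounds

F1 | step 8 | 1-diazo-3-methylbut-3-en-2-one | CC(=C)C(=O)C=[N+]=[N-]
F2 | step 6 | tert-butyl 4,6-bis(benzyloxy)-3-(ethenyloxy)-2-pentylbenzoate | CCCCCc1c(OC=C)c(OCc2ccccc2)cc(OCc2ccccc2)c1C(=O)OC(C)(C)C
F3 | step 6 | tert-butyl 4,6-bis(benzyloxy)-3-(1,2-dibromoethoxy)-2-pentylbenzoate (racemic) | CCCCCc1c(OC(Br)CBr)c(OCc2ccccc2)cc(OCc2ccccc2)c1C(=O)OC(C)(C)C
F4 | step 9 | tert-butyl 4,6-bis(benzyloxy)-3-{3-methyl-5-[(triisopropylsilyl)oxy]phenoxy}-2-pentylbenzoate | CCCCCc1c(Oc2cc(O[Si](C(C)C)(C(C)C)C(C)C)cc(C)c2)c(OCc2ccccc2)cc(OCc2ccccc2)c1C(=O)OC(C)(C)C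
F5 | step 9 | tert-butyl 4,6-bis(benzyloxy)-3-{2-bromo-3-methyl-5-[(triisopropylsilyl)oxy]phenoxy}-2-pentylbenzoate | CCCCCc1c(Oc2cc(O[Si](C(C)C)(C(C)C)C(C)C)cc(C)c2Br)c(OCc2ccccc2)cc(OCc2ccccc2)c1C(=O)OC(C)(C)C
F6 | step 14 | tert-butyl 4,6-bis(benzyloxy)-3-{[6-(benzyloxy)-1-oxo-3-pentyl-1H-isochromen-8-yl]oxy}-2-pentylbenzoate | CCCCCc1cc2cc(OCc3ccccc3)cc(Oc3c(OCc4ccccc4)cc(OCc4ccccc4)c(C(=O)OC(C)(C)C)c3CCCCC)c2c(=O)o1
F0 | step 15 | none | none
A1 | alternative 1 | 6-(benzyloxy)-8-hydroxy-3-pentyl-1H-isochromen-1-one | CCCCCc1cc2cc(OCc3ccccc3)cc(O)c2c(=O)o1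
A2 | alternative 1 | 6-(benzyloxy)-8-[(2-oxonon-3-en-3-yl)oxy]-3-pentyl-1H-isochromen-1-one (alkene geometry not fixed) | CCCCCC=C(Oc1cc(OCc2ccccc2)cc2cc(CCCCC)oc(=O)c12)C(C)=O
A3 | alternative 1 | dibenzyl malonate | O=C(CC(=O)OCc1ccccc1)OCc1ccccc1
A4 | alternative 1 | benzyl 3-{[6-(benzyloxy)-1-oxo-3-pentyl-1H-isochromen-8-yl]oxy}-4,6-dioxo-2-pentylcyclohexane-1-carboxylate (mixture of stereoisomers and enol forms) | CCCCCC1C(Oc2cc(OCc3ccccc3)cc3cc(CCCCC)oc(=O)c23)C(=O)CC(=O)C1C(=O)OCc1ccccc1
A5 | alternative 2 | 6-(benzyloxy)-8-{[4-methoxy-2,4-bis(trimethylsilyloxy)buta-1,3-dien-1-yl]oxy}-3-pentyl-1H-isochromen-1-one (alkene geometry not fixed) | COC(O[Si](C)(C)C)=CC(O[Si](C)(C)C)=COc1cc(OCc2ccccc2)cc2cc(CCCCC)oc(=O)c12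
A6 | alternative 2 | benzyl oct-2-ynoate | CCCCCC#CC(=O)OCc1ccccc1
A7 | alternative 2 | benzyl 3-{[6-(benzyloxy)-1-oxo-3-pentyl-1H-isochromen-8-yl]oxy}-4,6-dihydroxy-2-pentylbenzoate | CCCCCc1c(Oc2cc(OCc3ccccc3)cc3cc(CCCCC)oc(=O)c23)c(O)cc(O)c1C(=O)OCc1ccccc1
A8 | alternative 3 | 1,5-bis(benzyloxy)-2-(2-iodo-5-methoxyphenoxy)-3-pentylbenzene | COc1ccc(I)c(Oc2c(OCc3ccccc3)cc(OCc3ccccc3)cc2CCCCC)c1
A9 | alternative 3 | 2-pentyloxirane (racemic) | CCCCCC1CO1
A10 | alternative 3 | 8-[2,4-bis(benzyloxy)-6-pentylphenoxy]-6-methoxy-3-pentyl-3,4-dihydro-1H-isochromen-1-one (racemic) | CCCCCC1Cc2cc(OC)cc(Oc3c(OCc4ccccc4)cc(OCc4ccccc4)cc3CCCCC)c2C(=O)O1
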